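**Plan**

1. Target: (1S,4R)-trans-4-aryl-5-methoxytetralin-1-ol. Tetralin numbering is used throughout: C1 carbinol, C2, C3, C4 (naphthyl-bearing), C4a/C8a ring fusion, C5 (OMe), C8; naphthol atoms are primed.
2. Retrosynthesis: C8–H back to C8–Cl (temporary blocking group) and C3–C4 back to a C3=C4 alkene. The saturated ring of the resulting 1,2-dihydronaphthalene is then cut at C2–C3 and at C4–C4a in one radical [4+2] annulation.
3. Enabling feature: C4 is bound both to naphthol C2' and to C4a, and C4a lies ortho to C8a, which carries C1–C2. Aryl–C1–C2 is thus a 2-arylethyl radical (from a β-silyloxy acid by loss of CO2) and C3–C4 is a 2-ethynylnaphthalene whose vinyl radical at C4 closes on C4a.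
4. Forward: the anisole fragment with C1 and the C2 radical precursor (steps 1–5) and the naphthalene alkyne (steps 6–8) are joined and the saturated ring closed in step 9. Desilylation, alkene hydrogenation and dechlorination follow.
5. Stereochemistry: C1 (S) from Noyori asymmetric hydrogenation of a β-keto ester. C4 (R) from hydroxyl-directed hydrogenation of C3=C4, where delivery of H2 on the C1–OH face places the naphthyl group trans to OH.

Key step: step 9

Remark: 2-chloro-5-methoxybenzaldehyde and 8-methoxynaphthalen-1-ol are taken as purchasable; the chlorine para to OMe only serves to force ring closure at the position ortho to OMe.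

**Route**

Step 1
Reactants: 1 2-chloro-5-methoxybenzaldehyde; 2 ethyl diazoacetate
Product: 3 ethyl 3-(2-chloro-5-methoxyphenyl)-3-oxopropanoate
Conditions: NbCl5 (5 mol %), CH2Cl2, rt
Reagents that add atoms: none
Why: Roskamp reaction: the diazo carbon adds to the Lewis acid-activated aldehyde and a 1,2-hydride shift with loss of N2 should give the β-keto ester, the aryl chloride and methyl ether being inert.

Step 2
Reactants: 3 ethyl 3-(2-chloro-5-methoxyphenyl)-3-oxopropanoate
Product: 4 ethyl (3S)-3-(2-chloro-5-methoxyphenyl)-3-hydroxypropanoate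
Conditions: [RuCl(C6H6)((R)-BINAP)]Cl (1 mol %), H2 (50 bar), EtOH, 60 °C
Reagents that add atoms: none
Why: Noyori asymmetric hydrogenation of a β-keto ester: the chelated keto ester is reduced on one carbonyl face, the (R)-ligand being the antipode expected to give the (3S)-carbinol that becomes C1, and the aryl chloride is not touched by this catalyst.

Step 3
Reactants: 4 ethyl (3S)-3-(2-chloro-5-methoxyphenyl)-3-hydroxypropanoate
Product: 5 ethyl (3S)-3-[(tert-butyldimethylsilyl)oxy]-3-(2-chloro-5-methoxyphenyl)propanoate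
Conditions: TBSCl, imidazole, DMF, rt
Reagents that add atoms: tert-butyldimethylsilyl chloride, CC(C)(C)[Si](C)(C)Cl
Why: Standard silylation of a secondary benzylic alcohol, which masks the C1 hydroxyl for the ester activation and the radical step.

Step 4
Reactants: 5 ethyl (3S)-3-[(tert-butyldimethylsilyl)oxy]-3-(2-chloro-5-methoxyphenyl)propanoate
Product: 6 (3S)-3-[(tert-butyldimethylsilyl)oxy]-3-(2-chloro-5-methoxyphenyl)propanoic acid
Conditions: LiOH, THF–H2O, 0 °C to rt; then 1 M HCl to pH 3
Reagents that add atoms: lithium hydroxide, [Li+].[OH-]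
Why: Ester saponification run cold so that β-elimination of silanolate and silyl loss should not compete; the stereocentre is not involved.

Step 5
Reactants: 6 (3S)-3-[(tert-butyldimethylsilyl)oxy]-3-(2-chloro-5-methoxyphenyl)propanoic acid
Product: 7 1,3-dioxoisoindolin-2-yl (3S)-3-[(tert-butyldimethylsilyl)oxy]-3-(2-chloro-5-methoxyphenyl)propanoate
Conditions: N-hydroxyphthalimide, DIC, DMAP (cat.), CH2Cl2, rt
Reagents that add atoms: N-hydroxyphthalimide, O=C1c2ccccc2C(=O)N1O
Why: Carbodiimide (Steglich-type) esterification should give the redox-active ester needed for reductive decarboxylation.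

Step 6
Reactants: 8 8-methoxynaphthalen-1-ol
Product: 9 1-hydroxy-8-methoxynaphthalene-2-carbaldehyde
Conditions: MgCl2, Et3N, (CH2O)n, MeCN, reflux; then 1 M HCl
Reagents that add atoms: paraformaldehyde (as formaldehyde), C=O
Why: Casnati–Skattebøl ortho-formylation: formaldehyde is delivered within the magnesium naphtholate to C2', the only free ortho position, and a second formaldehyde oxidises the hydroxymethyl intermediate by hydride transfer.

Step 7
Reactants: 9 1-hydroxy-8-methoxynaphthalene-2-carbaldehyde
Product: 10 8-methoxy-1-[(triisopropylsilyl)oxy]naphthalene-2-carbaldehyde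
Conditions: TIPSOTf, 2,6-lutidine, CH2Cl2, 0 °C to rt
Reagents that add atoms: triisopropylsilyl triflate, CC(C)[Si](C(C)C)(C(C)C)OS(=O)(=O)C(F)(F)F
Why: Silyl triflate silylation of the hindered, hydrogen-bonded naphthol removes the phenolic O–H ahead of the organolithium and radical steps.

Step 8
Reactants: 10 8-methoxy-1-[(triisopropylsilyl)oxy]naphthalene-2-carbaldehyde
Product: 11 [(2-ethynyl-8-methoxynaphthalen-1-yl)oxy]triisopropylsilane
Conditions: TMSCHN2, LDA, THF, −78 °C to rt; then H2O
Reagents that add atoms: trimethylsilyldiazomethane, C[Si](C)(C)C=[N+]=[N-]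
Why: Colvin rearrangement: lithiated trimethylsilyldiazomethane adds to the aldehyde, Peterson elimination gives a diazoalkene, and loss of N2 with 1,2-hydrogen shift of the alkylidene carbene should give the terminal alkyne with the aryl silyl ether intact.

Step 9
Reactants: 7 1,3-dioxoisoindolin-2-yl (3S)-3-[(tert-butyldimethylsilyl)oxy]-3-(2-chloro-5-methoxyphenyl)propanoate; 11 [(2-ethynyl-8-methoxynaphthalen-1-yl)oxy]triisopropylsilane (2.5 equiv)
Product: 12 tert-butyl({(1S)-8-chloro-5-methoxy-4-[8-methoxy-1-(triisopropylsilyloxy)naphthalen-2-yl]-1,2-dihydronaphthalen-1-yl}oxy)dimethylsilane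
Conditions: fac-Ir(ppy)3 (1 mol %), DMF, blue LEDs (450 nm), rt, argon
Reagents that add atoms: none
Why: Photoexcited fac-Ir(ppy)3 should reduce 7, which loses phthalimide anion and CO2 to give the primary C2 radical; this adds to the terminal carbon of 11 (C2–C3 bond), the linear α-naphthyl vinyl radical at C4 attacks the anisole ring at C4a (C4–C4a bond), and the cyclohexadienyl radical is oxidised by tetravalent iridium (or by 7 in a chain) and deprotonated by phthalimide anion. The closest known reaction type is the radical [4+2] annulation of 2-arylethyl-type (benzylmalonyl) radicals with aryl alkynes to 1,2-dihydronaphthalenes under Mn(OAc)3 or photoredox conditions, here combined with the established decarboxylative radical generation from N-acyloxyphthalimides. The saturated ring closes by a 6-exo-trig ortho attack on the C4a=C5 bond of the arene, and the linear vinyl radical allows only the cis ring alkene. No stereocentre is formed: C1 is carried through because the radical sits on C2 and the β-silyloxy group does not fragment, and the C3=C4 alkene is kept for step 11. Regioselectivity of the addition is secured by the terminal alkyne and naphthyl stabilisation of the vinyl radical; regioselectivity of the closure by the chlorine at C8, which leaves C4a (ortho to OMe) as the only hydrogen-bearing ortho position; the two silyl ethers remove the O–H bonds from which the radicals could abstract hydrogen.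

Step 10
Reactants: 12 tert-butyl({(1S)-8-chloro-5-methoxy-4-[8-methoxy-1-(triisopropylsilyloxy)naphthalen-2-yl]-1,2-dihydronaphthalen-1-yl}oxy)dimethylsilane
Product: 13 (1S)-8-chloro-4-(1-hydroxy-8-methoxynaphthalen-2-yl)-5-methoxy-1,2-dihydronaphthalen-1-ol
Conditions: TBAF (3 equiv), AcOH (3 equiv), THF, 0 °C to rt
Reagents that add atoms: none
Why: Fluoride should cleave both Si–O bonds, and the acetic acid buffer keeps the medium from becoming basic or acidic enough to dehydrate the 1,2-dihydronaphthalen-1-ol to a naphthalene.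

Step 11
Reactants: 13 (1S)-8-chloro-4-(1-hydroxy-8-methoxynaphthalen-2-yl)-5-methoxy-1,2-dihydronaphthalen-1-ol
Product: 14 (1S,4R)-8-chloro-4-(1-hydroxy-8-methoxynaphthalen-2-yl)-5-methoxy-1,2,3,4-tetrahydronaphthalen-1-ol
Conditions: [Ir(cod)(PCy3)(py)]PF6 (5 mol %), H2 (1 atm), CH2Cl2, rt
Reagents that add atoms: none
Why: Hydroxyl-directed hydrogenation: the cationic iridium centre binds the homoallylic C1 hydroxyl (held pseudoaxial by the peri chlorine) and the C3=C4 alkene on the same face, so hydrogen is delivered cis to OH and the naphthyl group at the new C4 stereocentre should end up trans, giving (4R).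

Step 12
Reactants: 14 (1S,4R)-8-chloro-4-(1-hydroxy-8-methoxynaphthalen-2-yl)-5-methoxy-1,2,3,4-tetrahydronaphthalen-1-ol
Product: 15 (1S,4R)-4-(1-hydroxy-8-methoxynaphthalen-2-yl)-5-methoxy-1,2,3,4-tetrahydronaphthalen-1-ol
Conditions: 10% Pd/C, H2 (1 atm), Et3N, MeOH, rt
Reagents that add atoms: none
Why: Palladium-catalysed hydrogenolysis of the aryl C–Cl bond removes the blocking group, triethylamine trapping HCl so that acid-promoted hydrogenolysis of the benzylic alcohol should not set in; neither stereocentre is involved.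

**Compound list**

1 | 2-chloro-5-methoxybenzaldehyde | COc1ccc(Cl)c(C=O)c1 | starting material
2 | ethyl diazoacetate | CCOC(=O)C=[N+]=[N-] | starting material
3 | ethyl 3-(2-chloro-5-methoxyphenyl)-3-oxopropanoate | CCOC(=O)CC(=O)c1cc(OC)ccc1Cl | intermediate
4 | ethyl (3S)-3-(2-chloro-5-methoxyphenyl)-3-hydroxypropanoate | CCOC(=O)C[C@@H](c1cc(OC)ccc1Cl)O | intermediate
5 | ethyl (3S)-3-[(tert-butyldimethylsilyl)oxy]-3-(2-chloro-5-methoxyphenyl)propanoate | CCOC(=O)C[C@@H](c1cc(OC)ccc1Cl)O[Si](C)(C)C(C)(C)C | intermediate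
6 | (3S)-3-[(tert-butyldimethylsilyl)oxy]-3-(2-chloro-5-methoxyphenyl)propanoic acid | OC(=O)C[C@@H](c1cc(OC)ccc1Cl)O[Si](C)(C)C(C)(C)C | intermediate
7 | 1,3-dioxoisoindolin-2-yl (3S)-3-[(tert-butyldimethylsilyl)oxy]-3-(2-chloro-5-methoxyphenyl)propanoate | O=C(ON1C(=O)c2ccccc2C1=O)C[C@@H](c1cc(OC)ccc1Cl)O[Si](C)(C)C(C)(C)C | intermediate
8 | 8-methoxynaphthalen-1-ol | COc1cccc2cccc(O)c12 | starting material
9 | 1-hydroxy-8-methoxynaphthalene-2-carbaldehyde | COc1cccc2ccc(C=O)c(O)c12 | intermediate
10 | 8-methoxy-1-[(triisopropylsilyl)oxy]naphthalene-2-carbaldehyde | COc1cccc2ccc(C=O)c(O[Si](C(C)C)(C(C)C)C(C)C)c12 | intermediate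
11 | [(2-ethynyl-8-methoxynaphthalen-1-yl)oxy]triisopropylsilane | COc1cccc2ccc(C#C)c(O[Si](C(C)C)(C(C)C)C(C)C)c12 | intermediate
12 | tert-butyl({(1S)-8-chloro-5-methoxy-4-[8-methoxy-1-(triisopropylsilyloxy)naphthalen-2-yl]-1,2-dihydronaphthalen-1-yl}oxy)dimethylsilane | COc1ccc(Cl)c2c1C(c1ccc3cccc(OC)c3c1O[Si](C(C)C)(C(C)C)C(C)C)=CC[C@@H]2O[Si](C)(C)C(C)(C)C | intermediate
13 | (1S)-8-chloro-4-(1-hydroxy-8-methoxynaphthalen-2-yl)-5-methoxy-1,2-dihydronaphthalen-1-ol | COc1ccc(Cl)c2c1C(c1ccc3cccc(OC)c3c1O)=CC[C@@H]2O | intermediate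
14 | (1S,4R)-8-chloro-4-(1-hydroxy-8-methoxynaphthalen-2-yl)-5-methoxy-1,2,3,4-tetrahydronaphthalen-1-ol | COc1ccc(Cl)c2c1[C@@H](c1ccc3cccc(OC)c3c1O)CC[C@@H]2O | intermediate
15 | (1S,4R)-4-(1-hydroxy-8-methoxynaphthalen-2-yl)-5-methoxy-1,2,3,4-tetrahydronaphthalen-1-ol | COc1cccc2c1[C@@H](c1ccc3cccc(OC)c3c1O)CC[C@@H]2O | target

**Count and risks**

Total step count: 12. Longest linear sequence: 9 steps (steps 1–5 and 9–12).

Steps most likely to fail:

1. Step 9. The primary radical may be reduced or undergo a 1,2-aryl shift before it adds to the electron-rich alkyne. The vinyl radical may close on the chlorine-bearing ortho carbon with loss of chlorine, or at the ipso carbon, instead of on C4a. Fallback, from 7 and 11, returning at 12: 11 is deprotonated (n-BuLi, THF) and transmetalated with ZnCl2 to chloro{[8-methoxy-1-(triisopropylsilyloxy)naphthalen-2-yl]ethynyl}zinc F1. Nickel-catalysed decarboxylative alkynylation of 7 with it (NiCl2·6H2O, 2,2'-bipyridine, THF–DMF, rt) should form the C2–C3 bond and give the internal alkyne tert-butyl({(1S)-1-(2-chloro-5-methoxyphenyl)-4-[8-methoxy-1-(triisopropylsilyloxy)naphthalen-2-yl]but-3-yn-1-yl}oxy)dimethylsilane F2. A polar gold-catalysed 6-endo-dig hydroarylation ((Ph3P)AuNTf2, CH2Cl2, rt) then forms the C4–C4a bond ortho to OMe, the para position being blocked by chlorine, and gives 12.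

2. Step 11. Facial control may erode if the naphthol hydroxyl competes with the C1 hydroxyl for iridium; it can sit over either alkene face because rotation about the C4–C2' bond is slow. The hindered trisubstituted alkene may deactivate the catalyst, or traces of acid may dehydrate the dihydronaphthalenol to a naphthalene. Fallback, from 12, returning at 14: catalyst-controlled asymmetric hydrogenation of the fully silylated alkene with a chiral iridium P,N complex ([Ir(cod)(tBu-PHOX)][B(3,5-(CF3)2C6H3)4], H2 50 bar, CH2Cl2). The ligand antipode is chosen so that hydrogen enters cis to the silyloxy group, giving tert-butyl({(1S,4R)-8-chloro-5-methoxy-4-[8-methoxy-1-(triisopropylsilyloxy)naphthalen-2-yl]-1,2,3,4-tetrahydronaphthalen-1-yl}oxy)dimethylsilane F3. Desilylation (TBAF, AcOH, THF) then gives 14.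

3. Step 12. Cleavage of the hindered peri C–Cl bond may be slow, so that hydrogenolysis of the benzylic C1–O bond overtakes it. Fallback, from 12, returning at 15: the chlorine is removed while the carbinol is still silylated, by homogeneous palladium-catalysed transfer hydrodechlorination ([Pd(allyl)Cl(IPr)], IPr = 1,3-bis(2,6-diisopropylphenyl)imidazol-2-ylidene, NaOtBu, iPrOH, 60 °C), giving tert-butyl({(1S)-5-methoxy-4-[8-methoxy-1-(triisopropylsilyloxy)naphthalen-2-yl]-1,2-dihydronaphthalen-1-yl}oxy)dimethylsilane F4. Desilylation (TBAF, AcOH, THF) gives (1S)-4-(1-hydroxy-8-methoxynaphthalen-2-yl)-5-methoxy-1,2-dihydronaphthalen-1-ol F5. Hydroxyl-directed hydrogenation as in step 11 ([Ir(cod)(PCy3)(py)]PF6, H2, CH2Cl2) then gives 15 directly.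

Further compounds
F1 | step 9 | chloro{[8-methoxy-1-(triisopropylsilyloxy)naphthalen-2-yl]ethynyl}zinc | COc1cccc2ccc(C#C[Zn]Cl)c(O[Si](C(C)C)(C(C)C)C(C)C)c12
F2 | step 9 | tert-butyl({(1S)-1-(2-chloro-5-methoxyphenyl)-4-[8-methoxy-1-(triisopropylsilyloxy)naphthalen-2-yl]but-3-yn-1-yl}oxy)dimethylsilane | COc1cccc2ccc(C#CC[C@@H](c3cc(OC)ccc3Cl)O[Si](C)(C)C(C)(C)C)c(O[Si](C(C)C)(C(C)C)C(C)C)c12
F3 | step 11 | tert-butyl({(1S,4R)-8-chloro-5-methoxy-4-[8-methoxy-1-(triisopropylsilyloxy)naphthalen-2-yl]-1,2,3,4-tetrahydronaphthalen-1-yl}oxy)dimethylsilane | COc1ccc(Cl)c2c1[C@@H](c1ccc3cccc(OC)c3c1O[Si](C(C)C)(C(C)C)C(C)C)CC[C@@H]2O[Si](C)(C)C(C)(C)C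
F4 | step 12 | tert-butyl({(1S)-5-methoxy-4-[8-methoxy-1-(triisopropylsilyloxy)naphthalen-2-yl]-1,2-dihydronaphthalen-1-yl}oxy)dimethylsilane | COc1cccc2c1C(c1ccc3cccc(OC)c3c1O[Si](C(C)C)(C(C)C)C(C)C)=CC[C@@H]2O[Si](C)(C)C(C)(C)C
F5 | step 12 | (1S)-4-(1-hydroxy-8-methoxynaphthalen-2-yl)-5-methoxy-1,2-dihydronaphthalen-1-ol | COc1cccc2c1C(c1ccc3cccc(OC)c3c1O)=CC[C@@H]2O
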